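## The problem

Target 28 is a 1-aryltetralin. Ring B (C1, C2, C3, C4, C4a, C8a) is fused to the pentasubstituted ring A (C5 H, C6 OMe, C7 OH, C8 OMe) and carries a 4-hydroxy-3,5-dimethoxyphenyl ring on C1, the sulfated hydroxymethyl group C9' on C2 and the free hydroxymethyl group C9 on C3. The three stereocentres are contiguous, (1R,2S,3S), with C1/C2 and C2/C3 both trans. C3 is the one that can be obtained by resolution, and if it sits in a small ring beside C2 and C1 it can direct both. The two primary alcohols on C9 and C9' differ only in their distance from the C1 aryl group, so sulfating the finished diol would mean picking the more hindered of two near-equal hydroxyls beside two phenols. The alkyl hydrogen sulfate does not survive hot acid or solvolysis and is best carried as a salt. The two 2,6-dimethoxyphenols and the doubly benzylic C1–H are sensitive to oxidants, and C2 can epimerise while C9' is a carbonyl carbon. The enabling feature lies in ring A and the C4/C9' pair. The C7 phenol is para to C4a and both its ortho positions (C6, C8) carry methoxy groups, so its phenolate can only react through C4a. C4 and the oxygen on C9' stand 1,4 to each other through C3 and C2 and can be tied into a seven-membered cyclic sulfate. Attack of C4a on C4 then closes ring B and leaves the sulfate monoester on C9' in one event.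

## Retrosynthesis

**28 back to 26.** Only the lithium/proton exchange (28 from 27) and two O–benzyl bonds (27 from 26) are cut. Benzyl is chosen for O–C9 and for the pendant phenol because its removal is neutral and leaves a sulfate salt alone. Both oxygens must stay covered up to here. In the ring closure a free C9 alkoxide would close a tetrahydrofuran onto C9', and a free pendant phenolate would attack C4 through its ipso carbon to give a spiro five-membered ring. The forward steps ask only that hydrogenolysis spares the arenes and that the free acid is made cold and last.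

**26 back to 23 (C4–C4a).** The neighbouring cuts of ring B, C1–C8a (benzylic cation onto ring A) or C1–C2 with C3–C4 (cycloaddition), give a tetralin whose two hydroxymethyl groups must be told apart afterwards. The C4–C4a cut lets C4 leave an oxygen that is already tied through sulfur to the oxygen on C9', so the ring closure itself places the sulfate. Precursor 23 is simpler by one ring and already holds all three stereocentres on an open chain. The forward reaction must make C4a choose C4 over C9' and carbon over oxygen alkylation.

**23 back to 20.** The S–O bonds and the protecting group on O7 are cut, by way of 22 and the cyclic sulfite 21. The phenol is freed last (22 to 23) because the sulfite-to-sulfate oxidation (21 to 22) would not tolerate it. The methoxymethyl acetal is the one group that anhydrous acid can remove beside two benzyl ethers and a cyclic sulfate. The ring is built through the sulfite because a one-step sulfonyl transfer onto a 1,4-diol would stop at a monosulfonate, which closes to a tetrahydrofuran. Diol 20 carries no sulfur and asks only for clean ring formation at sulfur.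

**20 back to 19.** Both C–O bonds of the diol come from one lactone whose carbonyl carbon is C9' and whose ring CH2 is C4, with C9 outside the ring as its benzyl ether. This distinguishes the three CH2O groups without selective protection. C9' is a ring member in the lactone but a substituent in the tetralin, so the 2,3-trans tetralin corresponds to the 2,3-cis lactone 19. The reduction must be faster than epimerisation at C2.

**19 back to 14 and 16.** The C1–aryl bond to the pendant ring and the C2–H bond are cut: conjugate addition of the aryl group of 16 (as its Grignard reagent 17) to alkylidene lactone 14, then protonation of enolate 18. Adding ring A to a pendant-ring alkylidene would give the C1 epimer with the same facial preference. Alkylating a lactone enolate with a diarylmethyl electrophile would give the 2,3-trans lactone. In the order chosen, both new centres are set anti to C9 and come out correct. The precursors are an achiral aryl bromide and a lactone with one stereocentre.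

**14 back to 6 and 10.** The C1=C2 bond is cut as an aldol condensation through adduct 12. It must give the E-alkene, with ring A on the C3 side, because geometry and face together decide C1.

**Building blocks.** Lactone 6 comes from hydroxy lactone 5, made from resolved paraconic acid (salt 3 from racemic 1 and amine 2); its stereocentre becomes C3. Aldehyde 10 comes from 2,6-dimethoxyphenol 7 through acetal 8, which has only one kind of position open to ortho-metalation. Bromide 16 is the benzyl ether of 15.

## Roads not taken

**Alternative 1:** The cut runs through C2–C3 and C1–C8a and divides the skeleton into two identical sinapoyl imides A1. In the forward step FeCl3 in aqueous acetone oxidises two molecules of A1, the carbons alpha to the imides couple, one quinone methide tautomerises to a cinnamoyl unit, and its ring closes on the other quinone methide to give dihydronaphthalene A2.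
- Merits: the whole skeleton and the ring A pattern arise in one step from a single C6–C3 unit, with no phenol protection and auxiliaries that may bias the absolute sense.
- Weak points: A2 holds C9 and C9' at the same oxidation level with the same auxiliary. The C3=C4 double bond must still be reduced with control of C3. After reduction, two primary alcohols and two free phenols face a mono-sulfation that must hit the more hindered C9'. Induction from remote auxiliaries in a radical coupling is not secure.
- Comparison: up to the unsulfated diol this road is much shorter, and the chosen plan cannot match that. Against it the chosen plan sets a sulfate site fixed by mechanism and stereocentres that all trace to one resolved centre.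

**Alternative 2:** The cut is a [4+2] one through C1–C2 and C3–C4. Irradiation of benzaldehyde A3 gives the hydroxy-ortho-quinodimethane, which adds to dienophile A4 on a chiral titanium diolate template made from Ti(OiPr)4, giving tetralin A5.
- Merits: it is convergent, the E-dienophile delivers the 2,3-trans relation, and C9 (imide) and C9' (silyl ether) are differentiated from the start.
- Weak points: A3 is a pentasubstituted benzaldehyde that needs its own multistep synthesis. The geometry of the aryl-bearing diene terminus and the endo/exo mode decide C1. Enantiocontrol by the template on so hindered a diene is open. A5 carries a C4 hydroxyl that must be removed, and the sulfate still has to be put on with a sulfating reagent before the imide is reduced.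
- Comparison: on differentiating the two arms this road is as good as the chosen one, and it is more convergent. The chosen plan needs no sulfating reagent, no catalyst-controlled step and no deoxygenation, and its stereochemistry is substrate-controlled throughout.

**Alternative 3:** The cut takes C1 as a linchpin, through C1–C8a and the C1–aryl bond. BF3·OEt2 ionises the acetal of lactone A6, ring A closes onto C1, the benzylic ether ionises again, and 2,6-dimethoxyphenol (7) captures the cation through its para carbon to give lactone A7.
- Merits: ring B and the pendant ring are installed in one flask by well-known cation chemistry, 7 is used unprotected, and the lactone distinguishes C9' (carbonyl) from C9.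
- Weak points: capture by 7 can also occur at the carbons ortho to its methoxy groups. The trans-fused lactone can epimerise at C2 to the cis-fused isomer. From A7 the lactone must be opened, C9 protected, C9' reduced and then sulfated, which adds several steps and a sulfation.
- Comparison: the skeleton is built in fewer steps and with less mechanistic risk than the chosen key step. The chosen plan delivers the sulfate on the right oxygen without separate differentiation.

Key step: step 14

Remark on the chemistry: the less soluble salt of racemic 1 with 1-phenylethylamine (2) must contain the (R)-acid; the enantiomer of the amine that gives this pairing is meant.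

Remark on the chemistry: sulfate monoesters are carried as lithium salts (26, 27); the free hydrogen sulfate 28 is made only in the last step.

## Route

Step 1
Reactants: 1 racemic paraconic acid (5-oxotetrahydrofuran-3-carboxylic acid); 2 1-phenylethylamine, whichever enantiomer crystallises with the (R)-acid
Product: 3 1-phenylethylammonium (R)-5-oxotetrahydrofuran-3-carboxylate
Conditions: 2 (0.5 equiv), EtOH–acetone, 60 °C → 0 °C; recrystallise
Reagents that add atoms: none
Why: Classical resolution through diastereomeric ammonium carboxylate salts; the crystalline salt carries the (R)-acid, whose single stereocentre becomes C3 of the target.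

Step 2
Reactants: 3 1-phenylethylammonium (R)-5-oxotetrahydrofuran-3-carboxylate
Product: 5 (S)-4-(hydroxymethyl)dihydrofuran-2(3H)-one, via (R)-paraconic acid 4 (not isolated)
Conditions: 2 M HCl, EtOAc extraction; BH3·SMe2, THF, 0 °C → rt; MeOH
Reagents that add atoms: none
Why: Salt break, then chemoselective borane reduction of the carboxylic acid beside the lactone; the stereocentre is untouched (R becomes S by priority only), and the neutral work-up avoids acyl migration between the two hydroxymethyl arms, which would racemise 5.

Step 3
Reactants: 5 (S)-4-(hydroxymethyl)dihydrofuran-2(3H)-one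
Product: 6 (S)-4-[(benzyloxy)methyl]dihydrofuran-2(3H)-one
Conditions: BnOC(=NH)CCl3, TfOH (cat.), CH2Cl2–cyclohexane, 0 °C → rt
Reagents that add atoms: benzyl 2,2,2-trichloroacetimidate, N=C(OCc1ccccc1)C(Cl)(Cl)Cl
Why: Acid-catalysed O-benzylation with a trichloroacetimidate; no alkoxide is formed, so the translactonisation that would equilibrate 5 with its enantiomer under basic benzylation is avoided.

Step 4
Reactants: 7 2,6-dimethoxyphenol
Product: 8 1,3-dimethoxy-2-(methoxymethoxy)benzene
Conditions: MOMCl, iPr2NEt, CH2Cl2, 0 °C → rt
Reagents that add atoms: chloromethyl methyl ether, COCCl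
Why: O-alkylation of the phenol to its methoxymethyl acetal, which is stable to the organometallic, hydride and oxidation steps ahead and is cleaved later by anhydrous acid.

Step 5
Reactants: 8 1,3-dimethoxy-2-(methoxymethoxy)benzene
Product: 10 2,4-dimethoxy-3-(methoxymethoxy)benzaldehyde, via aryllithium 9 (not isolated)
Conditions: n-BuLi, TMEDA, THF, 0 °C; DMF, −78 °C → rt; H2O
Reagents that add atoms: N,N-dimethylformamide, CN(C)C=O
Why: Directed ortho-lithiation and formylation; the acetal oxygen has no free ortho position, so lithium goes next to a methoxy group, and the two such positions are equivalent.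

Step 6
Reactants: 6 (S)-4-[(benzyloxy)methyl]dihydrofuran-2(3H)-one; 10 2,4-dimethoxy-3-(methoxymethoxy)benzaldehyde
Product: 12 (3S,4S)-4-[(benzyloxy)methyl]-3-{[2,4-dimethoxy-3-(methoxymethoxy)phenyl](hydroxy)methyl}dihydrofuran-2(3H)-one (3,4-trans; both carbinol epimers), via lithium enolate 11 (not isolated)
Conditions: LiN(iPr)2, THF, −78 °C; 10, −78 °C; AcOH
Reagents that add atoms: none
Why: Aldol addition of the lactone lithium enolate to the aryl aldehyde; the electrophile adds anti to the C3 substituent, and both new centres are erased in the next step, so their ratio is irrelevant.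

Step 7
Reactants: 12 the aldol adduct
Product: 14 (S,E)-4-[(benzyloxy)methyl]-3-[2,4-dimethoxy-3-(methoxymethoxy)benzylidene]dihydrofuran-2(3H)-one, via mesylate 13 (not isolated)
Conditions: MsCl, Et3N, CH2Cl2, 0 °C; DBU, rt
Reagents that add atoms: none
Why: Mesylation and E1cB elimination give the conjugated alkylidene lactone as its thermodynamic E isomer (aryl anti to the carbonyl, on the C3 side); this geometry is needed for the configuration at C1.

Step 8
Reactants: 15 4-bromo-2,6-dimethoxyphenol
Product: 16 2-(benzyloxy)-5-bromo-1,3-dimethoxybenzene
Conditions: BnBr, K2CO3, DMF, 60 °C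
Reagents that add atoms: benzyl bromide, BrCc1ccccc1
Why: Williamson ether synthesis; the benzyl ether survives magnesium insertion and keeps the pendant ring from acting as a phenolate in the key step.

Step 9
Reactants: 16 2-(benzyloxy)-5-bromo-1,3-dimethoxybenzene; 14 the (S,E)-alkylidene lactone
Product: 19 (3S,4S)-4-[(benzyloxy)methyl]-3-{(R)-[4-(benzyloxy)-3,5-dimethoxyphenyl][2,4-dimethoxy-3-(methoxymethoxy)phenyl]methyl}dihydrofuran-2(3H)-one (3,4-cis), via arylmagnesium bromide 17 (not isolated), via magnesium enolate 18 (not isolated)
Conditions: 16, Mg, THF, 50 °C; CuBr·SMe2 (0.5 equiv per Grignard), THF–Me2S, −40 °C; 14, −40 → −10 °C; AcOH, THF, −78 °C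
Reagents that add atoms: none
Why: Copper-mediated conjugate addition of an aryl Grignard reagent to an alkylidene lactone; A(1,3) strain between ring A and C3 turns the CH2OBn group over one face, so the aryl group adds to C1 from the other face (with the E-alkene this gives 1R), and low-temperature protonation of enolate 18 at C2 from the same open face gives the kinetic 2,3-cis lactone.

Step 10
Reactants: 19 the 3,4-cis lactone
Product: 20 (2S,3R)-2-{(R)-[4-(benzyloxy)-3,5-dimethoxyphenyl][2,4-dimethoxy-3-(methoxymethoxy)phenyl]methyl}-3-[(benzyloxy)methyl]butane-1,4-diol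
Conditions: LiAlH4, THF, 0 °C; aq. NaOH work-up
Reagents that add atoms: none
Why: Hydride reduction of the lactone to the 1,4-diol (C9'–OH and C4–OH); reduction of the carbonyl is faster than enolisation, and once C9' is a CH2 group C2 can no longer epimerise.

Step 11
Reactants: 20 the 1,4-diol
Product: 21 (5S,6S)-5-{(R)-[4-(benzyloxy)-3,5-dimethoxyphenyl][2,4-dimethoxy-3-(methoxymethoxy)phenyl]methyl}-6-[(benzyloxy)methyl]-1,3,2-dioxathiepane 2-oxide (both configurations at sulfur)
Conditions: SOCl2, Et3N, CH2Cl2 (0.02 M), 0 °C
Reagents that add atoms: thionyl chloride, O=S(Cl)Cl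
Why: Cyclic sulfite formation from a diol; the second hydroxyl attacks sulfur of the chlorosulfite faster than anything displaces at carbon, which is the established entry to seven-membered sulfites of 1,4-diols.

Step 12
Reactants: 21 the cyclic sulfite
Product: 22 (5S,6S)-5-{(R)-[4-(benzyloxy)-3,5-dimethoxyphenyl][2,4-dimethoxy-3-(methoxymethoxy)phenyl]methyl}-6-[(benzyloxy)methyl]-1,3,2-dioxathiepane 2,2-dioxide
Conditions: RuCl3·xH2O (1 mol %), NaIO4, MeCN–EtOAc–H2O, 0 °C, short reaction time
Reagents that add atoms: sodium periodate, [Na+].[O-]I(=O)(=O)=O
Why: Catalytic ruthenium tetroxide (RuO4 from RuCl3 and NaIO4) oxidises the sulfite to the sulfate within minutes at 0 °C; all phenolic oxygens are etherified at this stage, which is why the oxidation is placed before the phenol is freed.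

Step 13
Reactants: 22 the cyclic sulfate methoxymethyl ether
Product: 23 (5S,6S)-5-{(R)-[4-(benzyloxy)-3,5-dimethoxyphenyl](3-hydroxy-2,4-dimethoxyphenyl)methyl}-6-[(benzyloxy)methyl]-1,3,2-dioxathiepane 2,2-dioxide
Conditions: TFA–CH2Cl2 (1:4), Et3SiH, 0 °C
Reagents that add atoms: none
Why: Acidolysis of the aryl methoxymethyl acetal in an anhydrous medium without nucleophiles, which leaves the cyclic sulfate and both benzyl ethers alone; the silane reduces the methoxymethyl cation before it can alkylate the electron-rich rings.

Step 14
Reactants: 23 the cyclic sulfate with free C7 phenol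
Product: 26 lithium [(1R,2S,3S)-1-[4-(benzyloxy)-3,5-dimethoxyphenyl]-3-[(benzyloxy)methyl]-7-hydroxy-6,8-dimethoxy-1,2,3,4-tetrahydronaphthalen-2-yl]methyl sulfate, via lithium phenolate 24 (not isolated), via dienone 25 (not isolated)
Conditions: LiOtBu (1.05 equiv), toluene (0.002 M), rt → 60 °C
Reagents that add atoms: lithium tert-butoxide, [Li+].CC(C)(C)[O-]
Why: Proposed new method: LiOtBu turns the C7 phenol into phenolate 24, whose oxygen is held by lithium between the two flanking methoxy groups and cannot reach either sulfate carbon, so the only nucleophilic site able to cyclise is the para carbon C4a. C4a displaces the sulfate oxygen from the primary carbon C4 in an SN2 step to give dienone 25, which tautomerises to the phenol, while the departing oxygen stays on sulfur as the lithium sulfate monoester on C9'. The closest known reaction types are base-induced tetralin formation from 4-arylbutyl sulfonates by aryl participation, para C-alkylation of hindered phenolates, and opening of cyclic sulfates by carbon nucleophiles to sulfate monoesters; their combination on a seven-membered cyclic sulfate is new. Ring B is closed by the C4–C4a bond in a 6-exo-tet mode (aryl participation of the Ar2-6 kind). No stereocentre is created (C4a in 25 is transient) and C1, C2 and C3 are not touched. Site selectivity between C4 and C9' is needed: attack at C9' would be a five-membered closure through the same π face, which aryl participation disfavours, and C9' is also the more hindered carbon, next to the diarylmethyl group. Carbon over oxygen alkylation is secured by the remote, blocked oxygen, by the lithium counter-ion in toluene and by high dilution, which suppresses intermolecular O-alkylation.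

Step 15
Reactants: 26 the dibenzyl lithium sulfate
Product: 27 lithium [(1R,2S,3S)-7-hydroxy-1-(4-hydroxy-3,5-dimethoxyphenyl)-3-(hydroxymethyl)-6,8-dimethoxy-1,2,3,4-tetrahydronaphthalen-2-yl]methyl sulfate
Conditions: H2 (1 atm), Pd/C, MeOH–THF, rt
Reagents that add atoms: none
Why: Hydrogenolysis of the alkyl and the aryl benzyl ether; the sulfate salt, the arenes and the three stereocentres are inert under these neutral conditions.

Step 16
Reactants: 27 the lithium salt of the target
Product: 28 [(1R,2S,3S)-7-hydroxy-1-(4-hydroxy-3,5-dimethoxyphenyl)-3-(hydroxymethyl)-6,8-dimethoxy-1,2,3,4-tetrahydronaphthalen-2-yl]methyl hydrogen sulfate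
Conditions: Dowex 50WX8 (H+ form), H2O–MeOH, 0 °C; freeze-dry at once
Reagents that add atoms: none
Why: Cation exchange of lithium for a proton on a sulfonic acid resin; the step is run cold and the eluate lyophilised directly because a free alkyl hydrogen sulfate hydrolyses autocatalytically on standing.

## Compound list

1 | racemic paraconic acid (5-oxotetrahydrofuran-3-carboxylic acid) | O=C1CC(C(=O)O)CO1 | starting material
2 | 1-phenylethylamine (one enantiomer; amine stereocentre left unspecified in the SMILES of 2 and 3) | CC(N)c1ccccc1 | starting material
3 | 1-phenylethylammonium (R)-5-oxotetrahydrofuran-3-carboxylate | CC([NH3+])c1ccccc1.O=C1OC[C@H](C(=O)[O-])C1 | intermediate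
4 | (R)-paraconic acid | O=C1OC[C@H](C(=O)O)C1 | intermediate (not isolated)
5 | (S)-4-(hydroxymethyl)dihydrofuran-2(3H)-one | O=C1OC[C@H](CO)C1 | intermediate
6 | (S)-4-[(benzyloxy)methyl]dihydrofuran-2(3H)-one | O=C1OC[C@H](COCc2ccccc2)C1 | intermediate
7 | 2,6-dimethoxyphenol | COc1cccc(OC)c1O | starting material
8 | 1,3-dimethoxy-2-(methoxymethoxy)benzene | COCOc1c(OC)cccc1OC | intermediate
9 | [2,4-dimethoxy-3-(methoxymethoxy)phenyl]lithium | [Li]c1ccc(OC)c(OCOC)c1OC | intermediate (not isolated)
10 | 2,4-dimethoxy-3-(methoxymethoxy)benzaldehyde | O=Cc1ccc(OC)c(OCOC)c1OC | intermediate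
11 | lithium enolate of 6 | [Li]OC1=C[C@@H](COCc2ccccc2)CO1 | intermediate (not isolated)
12 | (3S,4S)-4-[(benzyloxy)methyl]-3-{[2,4-dimethoxy-3-(methoxymethoxy)phenyl](hydroxy)methyl}dihydrofuran-2(3H)-one, both carbinol epimers | O=C1OC[C@H](COCc2ccccc2)[C@H]1C(O)c1ccc(OC)c(OCOC)c1OC | intermediate
13 | methanesulfonate of 12 | O=C1OC[C@H](COCc2ccccc2)[C@H]1C(OS(C)(=O)=O)c1ccc(OC)c(OCOC)c1OC | intermediate (not isolated)
14 | (S,E)-4-[(benzyloxy)methyl]-3-[2,4-dimethoxy-3-(methoxymethoxy)benzylidene]dihydrofuran-2(3H)-one | O=C1OC[C@H](COCc2ccccc2)/C1=C\c1ccc(OC)c(OCOC)c1OC | intermediate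
15 | 4-bromo-2,6-dimethoxyphenol | COc1cc(Br)cc(OC)c1O | starting material
16 | 2-(benzyloxy)-5-bromo-1,3-dimethoxybenzene | COc1cc(Br)cc(OC)c1OCc1ccccc1 | intermediate
17 | [4-(benzyloxy)-3,5-dimethoxyphenyl]magnesium bromide | COc1cc([Mg]Br)cc(OC)c1OCc1ccccc1 | intermediate (not isolated)
18 | bromomagnesium enolate of 19 (C1 R, C3 S; C2 trigonal) | COc1cc([C@@H](C2=C(O[Mg]Br)OC[C@@H]2COCc2ccccc2)c2ccc(OC)c(OCOC)c2OC)cc(OC)c1OCc1ccccc1 | intermediate (not isolated)
19 | (3S,4S)-4-[(benzyloxy)methyl]-3-{(R)-[4-(benzyloxy)-3,5-dimethoxyphenyl][2,4-dimethoxy-3-(methoxymethoxy)phenyl]methyl}dihydrofuran-2(3H)-one (3,4-cis) | COc1cc([C@@H]([C@@H]2C(=O)OC[C@@H]2COCc2ccccc2)c2ccc(OC)c(OCOC)c2OC)cc(OC)c1OCc1ccccc1 | intermediate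
20 | (2S,3R)-2-{(R)-[4-(benzyloxy)-3,5-dimethoxyphenyl][2,4-dimethoxy-3-(methoxymethoxy)phenyl]methyl}-3-[(benzyloxy)methyl]butane-1,4-diol | COc1cc([C@@H]([C@H](CO)[C@H](CO)COCc2ccccc2)c2ccc(OC)c(OCOC)c2OC)cc(OC)c1OCc1ccccc1 | intermediate
21 | cyclic sulfite of 20 (1,3,2-dioxathiepane 2-oxide, both configurations at sulfur) | COc1cc([C@@H]([C@@H]2COS(=O)OC[C@@H]2COCc2ccccc2)c2ccc(OC)c(OCOC)c2OC)cc(OC)c1OCc1ccccc1 | intermediate
22 | cyclic sulfate of 20 (1,3,2-dioxathiepane 2,2-dioxide), O7 as methoxymethyl ether | COc1cc([C@@H]([C@@H]2COS(=O)(=O)OC[C@@H]2COCc2ccccc2)c2ccc(OC)c(OCOC)c2OC)cc(OC)c1OCc1ccccc1 | intermediate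
23 | (5S,6S)-5-{(R)-[4-(benzyloxy)-3,5-dimethoxyphenyl](3-hydroxy-2,4-dimethoxyphenyl)methyl}-6-[(benzyloxy)methyl]-1,3,2-dioxathiepane 2,2-dioxide | COc1cc([C@@H]([C@@H]2COS(=O)(=O)OC[C@@H]2COCc2ccccc2)c2ccc(OC)c(O)c2OC)cc(OC)c1OCc1ccccc1 | intermediate (key-step precursor)
24 | lithium phenolate of 23 | COc1cc([C@@H]([C@@H]2COS(=O)(=O)OC[C@@H]2COCc2ccccc2)c2ccc(OC)c(O[Li])c2OC)cc(OC)c1OCc1ccccc1 | intermediate (not isolated)
25 | ring-closed cross-conjugated dienone (C4a–H, C7=O) as lithium sulfate | COc1cc([C@@H]2C3=C(OC)C(=O)C(OC)=CC3C[C@H](COCc3ccccc3)[C@H]2COS(=O)(=O)[O-])cc(OC)c1OCc1ccccc1.[Li+] | intermediate (not isolated)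
26 | lithium [(1R,2S,3S)-1-[4-(benzyloxy)-3,5-dimethoxyphenyl]-3-[(benzyloxy)methyl]-7-hydroxy-6,8-dimethoxy-1,2,3,4-tetrahydronaphthalen-2-yl]methyl sulfate | COc1cc([C@@H]2c3c(cc(OC)c(O)c3OC)C[C@H](COCc3ccccc3)[C@H]2COS(=O)(=O)[O-])cc(OC)c1OCc1ccccc1.[Li+] | intermediate (key-step product)
27 | lithium [(1R,2S,3S)-7-hydroxy-1-(4-hydroxy-3,5-dimethoxyphenyl)-3-(hydroxymethyl)-6,8-dimethoxy-1,2,3,4-tetrahydronaphthalen-2-yl]methyl sulfate | COc1cc([C@@H]2c3c(cc(OC)c(O)c3OC)C[C@H](CO)[C@H]2COS(=O)(=O)[O-])cc(OC)c1O.[Li+] | intermediate
28 | [(1R,2S,3S)-7-hydroxy-1-(4-hydroxy-3,5-dimethoxyphenyl)-3-(hydroxymethyl)-6,8-dimethoxy-1,2,3,4-tetrahydronaphthalen-2-yl]methyl hydrogen sulfate | COc1cc([C@@H]2c3c(cc(OC)c(O)c3OC)C[C@H](CO)[C@H]2COS(=O)(=O)O)cc(OC)c1O | target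

## Step count and the least certain steps

Total: 16 steps. Longest linear sequence: 13 steps (1, 2, 3, 6, 7, 9, 10, 11, 12, 13, 14, 15, 16). Steps 4–5 and step 8 are side branches.

**Step 14 (key step, proposed new method).** Three things are most likely to go wrong. The aggregated lithium phenolate may react sluggishly in toluene. Intermolecular O-alkylation may lead to oligomers if the dilution is insufficient. The site selectivity may be incomplete, through closure at C9' or participation of the benzyloxy-substituted pendant ring at C4. The fallback uses known chemistry and keeps the same bond. It sets out from 23, which is opened with LiI in THF at the less hindered carbon C4 (halide opening of a cyclic sulfate) to give lithium (2S,3S)-2-{(R)-[4-(benzyloxy)-3,5-dimethoxyphenyl](3-hydroxy-2,4-dimethoxyphenyl)methyl}-3-[(benzyloxy)methyl]-4-iodobutyl sulfate F1. Its phenolate (LiOtBu, THF–toluene) then closes ring B through the para carbon onto the primary iodide, the classical base-induced cyclisation of a 4-arylbutyl halide, and the route is rejoined at 26. In F1 the C9' oxygen is already a sulfate monoanion and no longer a leaving group, so the ring closure can only occur at C4.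

**Step 9.** The likely failure is loss of the kinetic cis relation at C2, through enolate equilibration or epimerisation during the quench, since the 2,3-trans lactone is the more stable one. Incomplete face selectivity at C1 is the second risk. The fallback separates bond formation from protonation. It sets out from 14 and 17; the conjugate addition is quenched warm and the crude treated with DBU to collect the material as the 3,4-trans lactone (3R,4S)-4-[(benzyloxy)methyl]-3-{(R)-[4-(benzyloxy)-3,5-dimethoxyphenyl][2,4-dimethoxy-3-(methoxymethoxy)phenyl]methyl}dihydrofuran-2(3H)-one F2. This is converted with LiN(iPr)2 at −78 °C into its salt-free lithium enolate F3 and protonated with the hindered donor 2,6-di-tert-butyl-4-methylphenol from the face opposite C9. The route is rejoined at 19.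

**Step 12.** The likely failure is over-oxidation of the electron-rich aryl rings or of the doubly benzylic C1–H by ruthenium tetroxide before the sulfite is consumed. The fallback avoids any oxidant. It sets out from diol 20, which is treated with SO2Cl2 and Et3N in CH2Cl2 at −78 °C to form the cyclic sulfate directly. This bypasses 21, makes no new compound (F0) and rejoins the route at 22.

**Step 13.** The likely failure is alkylation of the activated ring carbons by the methoxymethyl cation, or acid-induced ionisation of the cyclic sulfate with participation of an aryl ring. The fallback replaces protonolysis by silyl transfer. It sets out from 22, which with TMSOTf and 2,2'-bipyridyl in CH2Cl2 at 0 °C gives the aryl trimethylsilyl ether of 23, F4, the methoxymethyl group being taken up by the bipyridyl. Hydrolysis with pH 7 buffer then gives the phenol, and the route is rejoined at 23.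

## Further compounds

F1 | step 14 | lithium (2S,3S)-2-{(R)-[4-(benzyloxy)-3,5-dimethoxyphenyl](3-hydroxy-2,4-dimethoxyphenyl)methyl}-3-[(benzyloxy)methyl]-4-iodobutyl sulfate | COc1cc([C@@H]([C@H](COS(=O)(=O)[O-])[C@H](CI)COCc2ccccc2)c2ccc(OC)c(O)c2OC)cc(OC)c1OCc1ccccc1.[Li+]
F2 | step 9 | (3R,4S)-4-[(benzyloxy)methyl]-3-{(R)-[4-(benzyloxy)-3,5-dimethoxyphenyl][2,4-dimethoxy-3-(methoxymethoxy)phenyl]methyl}dihydrofuran-2(3H)-one (3,4-trans) | COc1cc([C@@H]([C@H]2C(=O)OC[C@@H]2COCc2ccccc2)c2ccc(OC)c(OCOC)c2OC)cc(OC)c1OCc1ccccc1
F3 | step 9 | lithium enolate of F2 and 19 | COc1cc([C@@H](C2=C(O[Li])OC[C@@H]2COCc2ccccc2)c2ccc(OC)c(OCOC)c2OC)cc(OC)c1OCc1ccccc1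
F0 | step 12 | none | none
F4 | step 13 | trimethylsilyl ether of 23 at O7 | COc1cc([C@@H]([C@@H]2COS(=O)(=O)OC[C@@H]2COCc2ccccc2)c2ccc(OC)c(O[Si](C)(C)C)c2OC)cc(OC)c1OCc1ccccc1
A1 | alternative 1 | (S,E)-4-benzyl-3-[3-(4-hydroxy-3,5-dimethoxyphenyl)acryloyl]oxazolidin-2-one | COc1cc(/C=C/C(=O)N2C(=O)OC[C@@H]2Cc2ccccc2)cc(OC)c1O
A2 | alternative 1 | trans-1-aryl-1,2-dihydronaphthalene-2,3-dicarboxylic bis-imide | COc1cc([C@@H]2c3c(cc(OC)c(O)c3OC)C=C(C(=O)N3C(=O)OC[C@@H]3Cc3ccccc3)[C@H]2C(=O)N2C(=O)OC[C@@H]2Cc2ccccc2)cc(OC)c1O
A3 | alternative 2 | 4-(benzyloxy)-2-[4-(benzyloxy)-3,5-dimethoxybenzyl]-3,5-dimethoxybenzaldehyde | O=Cc1cc(OC)c(OCc2ccccc2)c(OC)c1Cc1cc(OC)c(OCc2ccccc2)c(OC)c1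
A4 | alternative 2 | (E)-3-[4-(tert-butyldiphenylsilyloxy)but-2-enoyl]oxazolidin-2-one | O=C(/C=C/CO[Si](c1ccccc1)(c1ccccc1)C(C)(C)C)N1CCOC1=O
A5 | alternative 2 | 1-aryl-4-hydroxytetralin with C9 as imide and C9' as silyl ether | COc1cc([C@@H]2c3c(cc(OC)c(OCc4ccccc4)c3OC)[C@H](O)[C@H](C(=O)N3CCOC3=O)[C@H]2CO[Si](c2ccccc2)(c2ccccc2)C(C)(C)C)cc(OC)c1OCc1ccccc1
A6 | alternative 3 | 3,4-trans-4-[4-(benzyloxy)-3,5-dimethoxybenzyl]-3-(dimethoxymethyl)dihydrofuran-2(3H)-one | COC(OC)[C@@H]1C(=O)OC[C@H]1Cc1cc(OC)c(OCc2ccccc2)c(OC)c1
A7 | alternative 3 | trans,trans-1-aryltetralin fused to a trans lactone (carbonyl is C9') | COc1cc([C@@H]2c3c(cc(OC)c(OCc4ccccc4)c3OC)C[C@@H]3COC(=O)[C@@H]23)cc(OC)c1O
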